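**Retrosynthetic overview**
1. The strategy rests on the 1,3-diene of ring A (the cyclohexene): the endocyclic C3(CH3)=C4H bond is conjugated with the exocyclic C2=CH–CH(OH)CH3 bond, and the carbinol carbon sits on the side of C1, the ring CH that carries the side chain. This is the imprint of a vinylallene [4+2], and the carbinol oxygen can reach the first side-chain carbon on C1 as a δ-lactone.
2. Key disconnection: C4a–C8a and C1–C2, by a transannular Diels–Alder reaction of a 14-membered macrolactone that holds an axially chiral vinylallene and an E-enoate. Ring A, ring B (the methylated cyclohexane) and the δ-lactone form in one step.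
3. The macrolactone is closed first, at the enoate C=C, by an intramolecular Horner–Wadsworth–Emmons reaction. The allene comes from a palladium-catalysed anti-SN2′ coupling of a lactate-derived alkynyl cyclic carbonate with an E-alkenylboronate built by Evans alkylation and Evans syn aldol.
4. After the cycloaddition the lactone is reduced and opened by two Wittig homologations, the oxirane is set by Sharpless epoxidation, and one oxidation, one Wittig reaction and a fluoride deprotection finish the acid.
5. Ring order: 14-membered macrolactone, then rings A and B together with the δ-lactone, then the oxirane.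

Key step: step 17

Locants used below: the decalin is numbered as a naphthalene (C1 = CH bearing the side chain, C2 = alkylidene-bearing carbon, C3 = C–CH3, C4 = =CH, C4a and C8a = ring fusion, C5 = CH2, C6 and C8 = CH–CH3, C7 = carbinol or ketone carbon).

Step 1
Reactants: 1 methyl (R)-lactate
Product: 2 methyl (2R)-2-(tert-butyldimethylsilyloxy)propanoate
Conditions: TBSCl, imidazole, DMF, 0 °C to rt
Reagents that add atoms: tert-butyldimethylsilyl chloride, CC(C)(C)[Si](C)(C)Cl
Why: Imidazole-promoted O-silylation of the secondary alcohol should be clean and does not touch the lactate stereocentre.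

Step 2
Reactants: 2 methyl (2R)-2-(tert-butyldimethylsilyloxy)propanoate
Product: 3 (2R)-2-(tert-butyldimethylsilyloxy)propanal
Conditions: iBu2AlH (1.05 equiv), CH2Cl2, −78 °C; aq. KNaC4H4O6 (sodium potassium tartrate)
Reagents that add atoms: none
Why: Partial ester reduction should stop at the aluminium hemiacetal at −78 °C, and the configurationally labile aldehyde is used at once.

Step 3
Reactants: 3 (2R)-2-(tert-butyldimethylsilyloxy)propanal and 4 1-propynylmagnesium bromide
Product: 5 (2R,3S)-2-(tert-butyldimethylsilyloxy)hex-4-yn-3-ol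
Conditions: THF, −78 °C; aq. NH4Cl
Reagents that add atoms: none
Why: Non-chelated Felkin–Anh addition of the alkynyl Grignard reagent anti to the bulky, poorly coordinating silyloxy group should favour the anti (3S) carbinol, and the syn epimer is to be removed by chromatography.

Step 4
Reactants: 5 (2R,3S)-2-(tert-butyldimethylsilyloxy)hex-4-yn-3-ol
Product: 6 (2R,3S)-hex-4-yne-2,3-diol
Conditions: Bu4NF, THF, 0 °C to rt
Reagents that add atoms: none
Why: Fluoride-induced desilylation should free the diol without affecting either carbinol centre.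

Step 5
Reactants: 6 (2R,3S)-hex-4-yne-2,3-diol
Product: 7 (4R,5S)-4-methyl-5-(prop-1-yn-1-yl)-1,3-dioxolan-2-one
Conditions: 1,1'-carbonyldiimidazole, CH2Cl2, rt
Reagents that add atoms: 1,1'-carbonyldiimidazole, O=C(n1ccnc1)n1ccnc1
Why: Double acyl transfer from carbonyldiimidazole should close the five-membered cyclic carbonate (cis from the anti diol) with both C–O bonds intact.

Step 6
Reactants: 8 (R)-4-benzyl-3-propionyloxazolidin-2-one and 9 propargyl bromide
Product: 11 (R)-4-benzyl-3-[(2S)-2-methylpent-4-ynoyl]oxazolidin-2-one, via sodium enolate 10 (not isolated)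
Conditions: NaN(SiMe3)2, THF, −78 °C; then 9, −78 to −40 °C
Reagents that add atoms: none
Why: Evans asymmetric alkylation: the chelated Z-enolate should be propargylated on the face away from the benzyl group, which sets the (S) α-methyl centre.

Step 7
Reactants: 11 (R)-4-benzyl-3-[(2S)-2-methylpent-4-ynoyl]oxazolidin-2-one
Product: 12 (2S)-2-methylpent-4-yn-1-ol
Conditions: LiBH4, MeOH (1 equiv), Et2O, 0 °C
Reagents that add atoms: none
Why: Borohydride reduction of the exocyclic imide carbonyl should release the primary alcohol and the intact auxiliary without epimerisation.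

Step 8
Reactants: 12 (2S)-2-methylpent-4-yn-1-ol
Product: 13 (2S)-2-methylpent-4-ynal
Conditions: Dess–Martin periodinane, CH2Cl2, 0 °C to rt; solution used directly
Reagents that add atoms: none
Why: Dess–Martin oxidation is non-basic, so the volatile α-methyl aldehyde should keep its configuration when taken straight into the aldol.

Step 9
Reactants: 13 (2S)-2-methylpent-4-ynal and 14 (S)-4-benzyl-3-propionyloxazolidin-2-one
Product: 16 (S)-4-benzyl-3-[(2S,3R,4S)-3-hydroxy-2,4-dimethylhept-6-ynoyl]oxazolidin-2-one, via boron enolate 15 (not isolated)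
Conditions: Bu2BOTf, Et3N, CH2Cl2, −78 to 0 °C; then 13, −78 to 0 °C; pH 7 buffer, MeOH, H2O2
Reagents that add atoms: none
Why: Evans syn aldol through the Z-dibutylboron enolate and a chair Zimmerman–Traxler transition state: the (S)-auxiliary sets the 2S,3R pair of the all-syn triad.

Step 10
Reactants: 16 (S)-4-benzyl-3-[(2S,3R,4S)-3-hydroxy-2,4-dimethylhept-6-ynoyl]oxazolidin-2-one
Product: 17 (S)-4-benzyl-3-[(2S,3R,4S)-2,4-dimethyl-3-(triethylsilyloxy)hept-6-ynoyl]oxazolidin-2-one
Conditions: TESOTf, 2,6-lutidine, CH2Cl2, −78 °C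
Reagents that add atoms: triethylsilyl triflate, CC[Si](CC)(CC)OS(=O)(=O)C(F)(F)F
Why: Silyl triflate silylation of the hindered aldol carbinol should be fast at low temperature and avoids retro-aldol cleavage.

Step 11
Reactants: 17 (S)-4-benzyl-3-[(2S,3R,4S)-2,4-dimethyl-3-(triethylsilyloxy)hept-6-ynoyl]oxazolidin-2-one
Product: 18 (2R,3R,4S)-2,4-dimethyl-3-(triethylsilyloxy)hept-6-yn-1-ol
Conditions: LiBH4, MeOH (1 equiv), THF, 0 °C
Reagents that add atoms: none
Why: Reductive removal of the auxiliary with LiBH4 should give the primary alcohol while the triethylsilyl ether and the alkyne remain.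

Step 12
Reactants: 18 (2R,3R,4S)-2,4-dimethyl-3-(triethylsilyloxy)hept-6-yn-1-ol
Product: 20 (2R,3R,4S,6E)-2,4-dimethyl-7-(4,4,5,5-tetramethyl-1,3,2-dioxaborolan-2-yl)-3-(triethylsilyloxy)hept-6-en-1-ol, via O-boryl ether 19 (not isolated)
Conditions: pinacolborane (3 equiv), Cp2ZrHCl (10 mol %), Et3N (10 mol %), THF, 50 °C; aq. NaHCO3 work-up
Reagents that add atoms: pinacolborane, CC1(C)OBOC1(C)C
Why: Zirconium-catalysed alkyne hydroboration adds H and B syn with boron at the terminus to give the E-alkenylboronate; the free alcohol is borylated in passing and released again on aqueous work-up.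

Step 13
Reactants: 7 (4R,5S)-4-methyl-5-(prop-1-yn-1-yl)-1,3-dioxolan-2-one and 20 E-alkenylboronate
Product: 21 (2R,3R,4S,6E,11R)-2,4,8-trimethyl-3-(triethylsilyloxy)dodeca-6,8,9-triene-1,11-diol with an (aS) allene axis at C8=C9=C10
Conditions: Pd(PPh3)4 (5 mol %), THF–H2O (10:1), 40 °C
Reagents that add atoms: none
Why: Palladium-catalysed decarboxylative SN2′ coupling of a propargylic cyclic carbonate with an organoboron reagent: zerovalent palladium attacks the alkyne anti to the leaving C–O bond, the alkoxide left after loss of CO2 activates the boronate, and reductive elimination with retention should turn the (5S) centre into the (aS) axis.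

Step 14
Reactants: 21 vinylallene diol
Product: 22 (2S,3R,4S,6E,11R)-11-hydroxy-2,4,8-trimethyl-3-(triethylsilyloxy)dodeca-6,8,9-trienal, (aS) axis
Conditions: TEMPO (10 mol %), PhI(OAc)2 (1.2 equiv), CH2Cl2, rt
Reagents that add atoms: none
Why: Oxoammonium (TEMPO) oxidation is strongly biased toward primary over secondary alcohols and is non-basic, so the allenic carbinol and the new α-methyl aldehyde centre should survive.

Step 15
Reactants: 22 hydroxy aldehyde and 23 diethylphosphonoacetic acid
Product: 24 11-O-(diethylphosphonoacetyl) ester of 22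
Conditions: DCC, DMAP (cat.), CH2Cl2, 0 °C
Reagents that add atoms: none
Why: Steglich esterification of the only remaining hydroxyl should install the phosphonoacetate under conditions mild enough for the aldehyde and the allene.

Step 16
Reactants: 24 allenyl phosphonoacetate aldehyde
Product: 25 (3E,5R,6R,7S,9E,14R)-5,7,11,14-tetramethyl-6-(triethylsilyloxy)-1-oxacyclotetradeca-3,9,11,12-tetraen-2-one, (aS) axis at C11=C12=C13
Conditions: LiCl, iPr2NEt, MeCN, rt, 1 mM (slow addition)
Reagents that add atoms: none
Why: Masamune–Roush intramolecular Horner–Wadsworth–Emmons olefination at high dilution should close the 14-membered ring with an E-enoate, the weak amine base sparing the α-methyl-β-silyloxy aldehyde.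

Step 17
Reactants: 25 vinylallene enoate macrolactone
Product: 26 tricyclic cis-decalin dienyl δ-lactone
Conditions: toluene (5 mM, degassed, trace BHT), 90–110 °C, sealed tube
Reagents that add atoms: none
Why: Proposed new method: a thermal, concerted but asynchronous transannular [4+2], suprafacial on the dienophile, is expected between the s-cis CH=CH–C(CH3)=C unit of the vinylallene and the E-enoate, joining the enoate β-carbon to the alkene terminus (C8a–C4a) and the enoate α-carbon to the central allene carbon (C1–C2) and leaving the outer allene π-bond as the exocyclic alkylidene; the closest known reaction types are the transannular Diels–Alder reaction of 14-membered all-trans macrocyclic trienes and the tethered intramolecular vinylallene Diels–Alder reaction with axial-to-central chirality transfer. Ring A is the six-membered cycloaddition ring, ring B closes as a six-membered carbocycle through the four-carbon CH(CH3)–CH(OSiEt3)–CH(CH3)–CH2 strap lying endo in a chair with both methyls and the silyloxy group equatorial (hence the cis fusion), and the δ-lactone closes through the three-atom =CH–CH(CH3)–O–C(=O) strap with its carbonyl exo. The (aS) axis puts the carbinol carbon on one face of the diene, and because the short ester strap can deliver the enoate α-carbon only to that face and only exo, the axis alone should fix C1, C4a and C8a and the E geometry of the alkylidene, while C6, C7, C8 and the carbinol centre are carried through unchanged. The selectivity needed is attack syn to the carbinol-bearing allene substituent, which an untethered vinylallene would avoid on steric grounds, together with the exo-carbonyl, endo-chain topology; both are enforced by the ring, and the E ring alkene cannot reach the geometry for the competing [1,5]-hydrogen shift of the vinylallene. The sp diene terminus has no inside substituent and releases cumulene strain on bonding, which should offset the cost of turning the lactone ester toward s-cis, so moderate heating is expected to suffice.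

Step 18
Reactants: 26 tricyclic δ-lactone
Product: 27 lactol (anomer mixture)
Conditions: iBu2AlH (1.1 equiv), CH2Cl2, −78 °C; aq. KNaC4H4O6
Reagents that add atoms: none
Why: Partial reduction of a δ-lactone with iBu2AlH at −78 °C should stop at the lactol and leave the triethylsilyl ether and the diene alone.

Step 19
Reactants: 27 lactol and 28 2-(triphenylphosphoranylidene)propanal
Product: 29 hydroxy enal [C1: (E)-CH=C(CH3)–CHO; C2: (E)-=CH–CH(OH)CH3]
Conditions: toluene, 90 °C
Reagents that add atoms: none
Why: Wittig olefination of the lactol through its open hydroxy-aldehyde form with the stabilised α-methyl formyl ylide should give the E-enal under reversible oxaphosphetane control and free the allylic carbinol.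

Step 20
Reactants: 29 hydroxy enal
Product: 30 tert-butyldimethylsilyl ether of 29
Conditions: TBSCl, imidazole, DMF, rt
Reagents that add atoms: tert-butyldimethylsilyl chloride, CC(C)(C)[Si](C)(C)Cl
Why: Imidazole-mediated silylation protects the allylic carbinol without the strong silylating conditions that could enol-silylate the γ-branched enal.

Step 21
Reactants: 30 silyl-protected enal and 28 2-(triphenylphosphoranylidene)propanal
Product: 31 (1E,3E)-dienal [C1: CH=C(CH3)–CH=C(CH3)–CHO]
Conditions: toluene, 110 °C
Reagents that add atoms: none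
Why: A second Wittig homologation with the same stabilised ylide should add the next E-trisubstituted alkene, the α-methyl dienal product being too deactivated to react further.

Step 22
Reactants: 31 dienal
Product: 32 (1E,3E)-dienol [C1: CH=C(CH3)–CH=C(CH3)–CH2OH]
Conditions: NaBH4, CeCl3·7H2O, MeOH, −20 °C
Reagents that add atoms: none
Why: Luche reduction should deliver hydride 1,2 to the conjugated aldehyde and leave the dienes and silyl ethers untouched.

Step 23
Reactants: 32 dienol
Product: 33 diol with free 7-OH
Conditions: HF·pyridine, pyridine, THF, 0 °C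
Reagents that add atoms: none
Why: Buffered HF·pyridine should cleave the triethylsilyl ether much faster than the tert-butyldimethylsilyl ether, and doing this before any oxirane is present avoids exposing a vinyl epoxide to a silyl-cleaving acid.

Step 24
Reactants: 33 diol
Product: 34 epoxy diol [C1: (E)-CH=C(CH3)–(2S,3S)-3-(hydroxymethyl)-3-methyloxiran-2-yl]
Conditions: Ti(OiPr)4 (20 mol %), L-(+)-diethyl tartrate (25 mol %), tBuOOH (decane), 4 Å sieves, CH2Cl2, −20 °C
Reagents that add atoms: tert-butyl hydroperoxide, CC(C)(C)OO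
Why: Sharpless asymmetric epoxidation acts only on the alkene of the titanium-bound allylic alcohol, and the L-(+)-tartrate should deliver oxygen to the face that gives the (2S,3S)-oxirane, setting both epoxide centres.

Step 25
Reactants: 34 epoxy diol
Product: 35 keto epoxy aldehyde
Conditions: Dess–Martin periodinane (3 equiv), NaHCO3, CH2Cl2, 0 °C to rt
Reagents that add atoms: none
Why: Buffered Dess–Martin oxidation should convert the ring carbinol to the C7 ketone and the epoxy alcohol to the epoxy aldehyde in one operation without opening the vinyl oxirane; the flanking methyls are equatorial, so any enolisation returns the same configuration.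

Step 26
Reactants: 36 bromoacetyl bromide and 37 2-(trimethylsilyl)ethanol
Product: 38 2-(trimethylsilyl)ethyl bromoacetate
Conditions: pyridine, CH2Cl2, 0 °C
Reagents that add atoms: none
Why: Acylation of the primary alcohol by the acid bromide is a routine esterification.

Step 27
Reactants: 38 2-(trimethylsilyl)ethyl bromoacetate and 39 triphenylphosphine
Product: 41 2-(trimethylsilyl)ethyl (triphenylphosphoranylidene)acetate, via phosphonium bromide 40 (not isolated)
Conditions: toluene, rt; then aq. NaOH, CH2Cl2
Reagents that add atoms: none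
Why: SN2 quaternisation of the phosphine followed by deprotonation of the acidic α-CH2 gives the stabilised Wittig ylide.

Step 28
Reactants: 35 keto epoxy aldehyde and 41 stabilised ylide
Product: 42 2-(trimethylsilyl)ethyl (E)-enoate, silyl-protected target
Conditions: CH2Cl2, 0 °C to rt
Reagents that add atoms: none
Why: The stabilised ylide should react only with the aldehyde (the hindered 2,6-dimethylcyclohexanone is inert) and give the E-enoate by a Wittig reaction.

Step 29
Reactants: 42 protected target
Product: 43 target CNP0414188.1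
Conditions: Bu4NF, AcOH (1:1), THF, 0 °C to rt
Reagents that add atoms: none
Why: Buffered fluoride should cleave the silyl ether and, by β-elimination of the 2-(trimethylsilyl)ethyl group, the ester, under conditions mild enough for the vinyl oxirane and the ketone.

**Compound list**
1 | methyl (R)-lactate | C[C@@H](O)C(=O)OC | starting material
2 | methyl (2R)-2-(tert-butyldimethylsilyloxy)propanoate | C[C@@H](O[Si](C)(C)C(C)(C)C)C(=O)OC | intermediate
3 | (2R)-2-(tert-butyldimethylsilyloxy)propanal | C[C@@H](O[Si](C)(C)C(C)(C)C)C=O | intermediate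
4 | 1-propynylmagnesium bromide | CC#C[Mg]Br | starting material
5 | (2R,3S)-2-(tert-butyldimethylsilyloxy)hex-4-yn-3-ol (anti) | C[C@@H](O[Si](C)(C)C(C)(C)C)[C@@H](O)C#CC | intermediate
6 | (2R,3S)-hex-4-yne-2,3-diol | C[C@@H](O)[C@@H](O)C#CC | intermediate
7 | (4R,5S)-4-methyl-5-(prop-1-yn-1-yl)-1,3-dioxolan-2-one | C[C@H]1OC(=O)O[C@H]1C#CC | intermediate
8 | (R)-4-benzyl-3-propionyloxazolidin-2-one | CCC(=O)N1[C@H](Cc2ccccc2)COC1=O | starting material
9 | propargyl bromide | C#CCBr | starting material
10 | sodium (Z)-enolate of 8 | C/C=C(\[O-])N1[C@H](Cc2ccccc2)COC1=O.[Na+] | intermediate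
11 | (R)-4-benzyl-3-[(2S)-2-methylpent-4-ynoyl]oxazolidin-2-one | C#CC[C@H](C)C(=O)N1[C@H](Cc2ccccc2)COC1=O | intermediate
12 | (2S)-2-methylpent-4-yn-1-ol | C#CC[C@H](C)CO | intermediate
13 | (2S)-2-methylpent-4-ynal | C#CC[C@H](C)C=O | intermediate
14 | (S)-4-benzyl-3-propionyloxazolidin-2-one | CCC(=O)N1[C@@H](Cc2ccccc2)COC1=O | starting material
15 | (Z)-dibutylboron enolate of 14 | C/C=C(\OB(CCCC)CCCC)N1[C@@H](Cc2ccccc2)COC1=O | intermediate
16 | (S)-4-benzyl-3-[(2S,3R,4S)-3-hydroxy-2,4-dimethylhept-6-ynoyl]oxazolidin-2-one (all-syn aldol) | C#CC[C@H](C)[C@@H](O)[C@H](C)C(=O)N1[C@@H](Cc2ccccc2)COC1=O | intermediate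
17 | (S)-4-benzyl-3-[(2S,3R,4S)-2,4-dimethyl-3-(triethylsilyloxy)hept-6-ynoyl]oxazolidin-2-one | C#CC[C@H](C)[C@@H](O[Si](CC)(CC)CC)[C@H](C)C(=O)N1[C@@H](Cc2ccccc2)COC1=O | intermediate
18 | (2R,3R,4S)-2,4-dimethyl-3-(triethylsilyloxy)hept-6-yn-1-ol | C#CC[C@H](C)[C@@H](O[Si](CC)(CC)CC)[C@H](C)CO | intermediate
19 | O-pinacolboryl ether of 20 | CC1(C)OB(/C=C/C[C@H](C)[C@@H](O[Si](CC)(CC)CC)[C@H](C)COB2OC(C)(C)C(C)(C)O2)OC1(C)C | intermediate
20 | (2R,3R,4S,6E)-2,4-dimethyl-7-(4,4,5,5-tetramethyl-1,3,2-dioxaborolan-2-yl)-3-(triethylsilyloxy)hept-6-en-1-ol | CC1(C)OB(/C=C/C[C@H](C)[C@@H](O[Si](CC)(CC)CC)[C@H](C)CO)OC1(C)C | intermediate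
21 | (2R,3R,4S,6E,11R)-2,4,8-trimethyl-3-(triethylsilyloxy)dodeca-6,8,9-triene-1,11-diol, (aS) allene axis at C8=C9=C10 | C[C@@H](O)C([H])=[C@@]=C(C)/C=C/C[C@H](C)[C@@H](O[Si](CC)(CC)CC)[C@H](C)CO | intermediate
22 | (2S,3R,4S,6E,11R)-11-hydroxy-2,4,8-trimethyl-3-(triethylsilyloxy)dodeca-6,8,9-trienal, (aS) axis | C[C@@H](O)C([H])=[C@@]=C(C)/C=C/C[C@H](C)[C@@H](O[Si](CC)(CC)CC)[C@H](C)C=O | intermediate
23 | diethylphosphonoacetic acid | OC(=O)CP(=O)(OCC)OCC | starting material
24 | 11-O-(diethylphosphonoacetyl) ester of 22 | C[C@@H](OC(=O)CP(=O)(OCC)OCC)C([H])=[C@@]=C(C)/C=C/C[C@H](C)[C@@H](O[Si](CC)(CC)CC)[C@H](C)C=O | intermediate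
25 | (3E,5R,6R,7S,9E,14R)-5,7,11,14-tetramethyl-6-(triethylsilyloxy)-1-oxacyclotetradeca-3,9,11,12-tetraen-2-one, (aS) axis at C11=C12=C13 | C[C@H]1OC(=O)/C=C/[C@@H](C)[C@H](O[Si](CC)(CC)CC)[C@@H](C)C/C=C/C(C)=[C@]=C1[H] | intermediate
26 | tricyclic δ-lactone: cis-fused 3,6,8-trimethyl-7-(triethylsilyloxy)-1,2,4a,5,6,7,8,8a-octahydronaphthalene with C3=C4, whose C1 carries the lactone C=O and whose exocyclic C2=CH–CH(CH3)–O closes the six-membered lactone; H-4a and H-8a cis to each other, to the C1 carbonyl carbon and to both methyls; 7-OSiEt3 trans to the methyls; lactone CH(CH3) centre R | CC1=C[C@H]2C[C@H](C)[C@@H](O[Si](CC)(CC)CC)[C@H](C)[C@H]2[C@@H]3C(=O)O[C@H](C)C=C13 | intermediate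
27 | lactol of 26 (C=O reduced to CH–OH, anomer mixture) | CC1=C[C@H]2C[C@H](C)[C@@H](O[Si](CC)(CC)CC)[C@H](C)[C@H]2[C@@H]3C(O)O[C@H](C)C=C13 | intermediate
28 | 2-(triphenylphosphoranylidene)propanal | CC(C=O)=P(c1ccccc1)(c1ccccc1)c1ccccc1 | starting material
29 | hydroxy enal: core of 26 with C1 bearing (E)-CH=C(CH3)–CHO and C2 bearing the (E)-alkylidene =CH–CH(OH)CH3 with (R)-carbinol | CC1=C[C@H]2C[C@H](C)[C@@H](O[Si](CC)(CC)CC)[C@H](C)[C@H]2[C@H](/C=C(\C)C=O)/C1=C\[C@@H](C)O | intermediate
30 | tert-butyldimethylsilyl ether of 29 at the (R)-carbinol | CC1=C[C@H]2C[C@H](C)[C@@H](O[Si](CC)(CC)CC)[C@H](C)[C@H]2[C@H](/C=C(\C)C=O)/C1=C\[C@@H](C)O[Si](C)(C)C(C)(C)C | intermediate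
31 | dienal: as 30 with C1 bearing (1E,3E)-CH=C(CH3)–CH=C(CH3)–CHO | CC1=C[C@H]2C[C@H](C)[C@@H](O[Si](CC)(CC)CC)[C@H](C)[C@H]2[C@H](/C=C(\C)/C=C(\C)C=O)/C1=C\[C@@H](C)O[Si](C)(C)C(C)(C)C | intermediate
32 | dienol: as 31 with CH2OH in place of CHO | CC1=C[C@H]2C[C@H](C)[C@@H](O[Si](CC)(CC)CC)[C@H](C)[C@H]2[C@H](/C=C(\C)/C=C(\C)CO)/C1=C\[C@@H](C)O[Si](C)(C)C(C)(C)C | intermediate
33 | diol: 32 with free 7-OH | CC1=C[C@H]2C[C@H](C)[C@@H](O)[C@H](C)[C@H]2[C@H](/C=C(\C)/C=C(\C)CO)/C1=C\[C@@H](C)O[Si](C)(C)C(C)(C)C | intermediate
34 | epoxy diol: C1 bears (E)-CH=C(CH3)–[(2S,3S)-3-(hydroxymethyl)-3-methyloxiran-2-yl]; 7-OH free; carbinol as tert-butyldimethylsilyl ether | CC1=C[C@H]2C[C@H](C)[C@@H](O)[C@H](C)[C@H]2[C@H](/C=C(\C)[C@@H]2O[C@@]2(C)CO)/C1=C\[C@@H](C)O[Si](C)(C)C(C)(C)C | intermediate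
35 | keto epoxy aldehyde: C7 ketone, oxirane bearing CHO in place of CH2OH | CC1=C[C@H]2C[C@H](C)C(=O)[C@H](C)[C@H]2[C@H](/C=C(\C)[C@@H]2O[C@@]2(C)C=O)/C1=C\[C@@H](C)O[Si](C)(C)C(C)(C)C | intermediate
36 | bromoacetyl bromide | BrCC(Br)=O | starting material
37 | 2-(trimethylsilyl)ethanol | C[Si](C)(C)CCO | starting material
38 | 2-(trimethylsilyl)ethyl bromoacetate | C[Si](C)(C)CCOC(=O)CBr | intermediate
39 | triphenylphosphine | c1ccc(cc1)P(c1ccccc1)c1ccccc1 | starting material
40 | [2-oxo-2-(2-trimethylsilylethoxy)ethyl]triphenylphosphonium bromide | C[Si](C)(C)CCOC(=O)C[P+](c1ccccc1)(c1ccccc1)c1ccccc1.[Br-] | intermediate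
41 | 2-(trimethylsilyl)ethyl (triphenylphosphoranylidene)acetate | C[Si](C)(C)CCOC(=O)C=P(c1ccccc1)(c1ccccc1)c1ccccc1 | intermediate
42 | 2-(trimethylsilyl)ethyl ester of the O-tert-butyldimethylsilyl target | CC1=C[C@H]2C[C@H](C)C(=O)[C@H](C)[C@H]2[C@H](/C=C(\C)[C@@H]2O[C@@]2(C)/C=C/C(=O)OCC[Si](C)(C)C)/C1=C\[C@@H](C)O[Si](C)(C)C(C)(C)C | intermediate
43 | CNP0414188.1: (2E)-3-[(2S,3S)-3-[(1E)-1-[(1R,2E,4aS,6S,8R,8aR)-2-[(2R)-2-hydroxypropylidene]-3,6,8-trimethyl-7-oxo-1,2,4a,5,6,7,8,8a-octahydronaphthalen-1-yl]prop-1-en-2-yl]-2-methyloxiran-2-yl]prop-2-enoic acid | CC1=C[C@H]2C[C@H](C)C(=O)[C@H](C)[C@H]2[C@H](/C=C(\C)[C@@H]2O[C@@]2(C)/C=C/C(=O)O)/C1=C\[C@@H](C)O | target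

**Step count**
Total steps: 29 (27 on the main line and its two fragments, 2 for ylide 41).
Longest linear sequence: 22 steps (from 8 through steps 6–25, then 28 and 29).

**Steps most likely to fail**

Step 17 (transannular vinylallene Diels–Alder). The macrocycle may fail to reach the doubly strapped transition state, because the lactone ester has to rotate toward s-cis, so that slow oligomerisation or decomposition of the allene could outrun cycloaddition.

Step 19 (Wittig opening of the lactol). The lactol may open too slowly for the weakly nucleophilic formyl ylide, and prolonged heating could epimerise the doubly activated C1 centre of the transient hydroxy aldehyde or let the freed carbinol add back to the enal. In the fallback the aldehyde is released from an acyclic, already silylated precursor instead of through the lactol equilibrium. It sets out from lactone 26 and comes back at enal 30. Aminolysis of 26 with MeNH(OMe)·HCl and Me3Al would give the hydroxy Weinreb amide F1. TBSOTf/2,6-lutidine would give the silylated Weinreb amide F2. iBu2AlH at −78 °C would give the silylated C1 aldehyde F3, and the Wittig reaction of F3 with 28 would give 30.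

Step 16 (Horner–Wadsworth–Emmons macrocyclisation). Intermolecular olefination to dimers and oligomers, or base-induced epimerisation or β-elimination of the α-methyl-β-silyloxy aldehyde, may compete with ring closure. In the fallback the ring is closed at the ester C–O bond instead of the C=C bond. It sets out from hydroxy aldehyde 22 and comes back at macrolactone 25. Wittig reaction of 22 with methyl (triphenylphosphoranylidene)acetate would give the E-enoate hydroxy ester F4. LiOH in THF–H2O at 0 °C would give the seco acid F5. Shiina macrolactonisation of F5 (2-methyl-6-nitrobenzoic anhydride, DMAP, high dilution, rt) would give 25.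

**Further compounds**
F1 | step 19 | hydroxy Weinreb amide (C1–C(=O)N(CH3)OCH3, free (R)-carbinol) | CC1=C[C@H]2C[C@H](C)[C@@H](O[Si](CC)(CC)CC)[C@H](C)[C@H]2[C@H](C(=O)N(C)OC)/C1=C\[C@@H](C)O
F2 | step 19 | tert-butyldimethylsilyl ether of F1 | CC1=C[C@H]2C[C@H](C)[C@@H](O[Si](CC)(CC)CC)[C@H](C)[C@H]2[C@H](C(=O)N(C)OC)/C1=C\[C@@H](C)O[Si](C)(C)C(C)(C)C
F3 | step 19 | silylated C1 aldehyde | CC1=C[C@H]2C[C@H](C)[C@@H](O[Si](CC)(CC)CC)[C@H](C)[C@H]2[C@H](C=O)/C1=C\[C@@H](C)O[Si](C)(C)C(C)(C)C
F4 | step 16 | methyl E-enoate hydroxy ester (two-carbon homologue of 22) | C[C@@H](O)C([H])=[C@@]=C(C)/C=C/C[C@H](C)[C@@H](O[Si](CC)(CC)CC)[C@H](C)/C=C/C(=O)OC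
F5 | step 16 | seco acid of 25 | C[C@@H](O)C([H])=[C@@]=C(C)/C=C/C[C@H](C)[C@@H](O[Si](CC)(CC)CC)[C@H](C)/C=C/C(=O)O
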